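**Retrosynthetic overview**

1. Numbering (cadinane type): ring A = C1–C2–C3–C4=C5–C6, ring B = C1–C6–C7–C8–C9–C10. C7 carries C11(=C13H2)–C12O2H, C10 the exocyclic C14H2, C4 the C15H2OH group, C8 the ester oxygen.
2. Enabling feature: in ring B the C6–C7 bond joins the ring-fusion CH (C6, bearing C5 of ring A) to a CH that carries an sp2 carbon (C11). C5 and C11 are cis, the C8 oxygen is trans to C11, and the sp2 carbon C10 lies 1,4 to C7. This is the imprint of an endo Diels–Alder adduct of a 2-silyloxy diene C9=C10(OSi)–C1=C6(–vinyl) with an (E)-β-acyloxy enone C8=C7–C11(=O).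
3. Disconnections: C12 acid from the allylic alcohol; ring A by ring-closing metathesis at C4=C5; the alkenes at C4, C10 and C11 by one threefold methylenation of a triketone; C1–C2 by Mukaiyama–Michael addition to the regiodefined enol ether, anti to the C6/C7 groups (this sets the trans ring fusion); ring B by the Diels–Alder reaction that forms C6–C7 and C8–C9.
4. Fragments: a silyloxy triene from acrolein; an enol-ester dienophile whose C8 oxygen already carries the complete (S)-side chain as its acetonide (from the malic-acid-derived ester); a silyloxymethyl vinyl ketone that supplies C2–C3–C4–C15.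
5. Ring order: ring B first (Diels–Alder), ring A last (metathesis).

Key step: step 10

Assumption: the (S)-configured cationic oxazaborolidine is taken to expose the enone face of the dienophile that leads to the (1S,5S,6S) adduct, by analogy with its behaviour towards (E)-β-substituted enones; if the sense proves opposite, the (R)-catalyst is used.

**Route**

Step 1
Reactants: 1 methyl 2-[(4S)-2,2-dimethyl-1,3-dioxolan-4-yl]acetate
Product: 4 methyl 2-[(4S)-2,2-dimethyl-1,3-dioxolan-4-yl]prop-2-enoate, via Mannich base 2 (not isolated), via ammonium iodide 3 (not isolated)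
Conditions: LiN(iPr)2, THF, −78 °C; Me2N=CH2 I, −78 → −20 °C; MeI, rt; DBU, rt
Reagents that add atoms: N,N-dimethylmethyleneiminium iodide (Eschenmoser's salt) C=[N+](C)C.[I-]
Why: Eschenmoser α-methylenation, in which the lithium ester enolate is trapped in a Mannich reaction at −78 °C faster than it can expel the β-alkoxide and quaternisation followed by E1cB loss of trimethylamine makes the α-carbon sp2 without touching the dioxolane stereocentre.

Step 2
Reactants: 4 methyl 2-[(4S)-2,2-dimethyl-1,3-dioxolan-4-yl]prop-2-enoate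
Product: 5 2-[(4S)-2,2-dimethyl-1,3-dioxolan-4-yl]prop-2-enoic acid
Conditions: LiOH·H2O, THF/H2O, 0 °C → rt; 1 M HCl to pH 4, 0 °C
Reagents that add atoms: lithium hydroxide [Li+].[OH-]
Why: Saponification of the methyl ester should proceed cleanly because the acetonide is base-stable and the stereocentre is not α to the carbonyl and cannot epimerise.

Step 3
Reactants: 6 2-chloro-N-methoxy-N-methylacetamide
Product: 7 N-methoxy-2-[(4-methoxyphenyl)methoxy]-N-methylacetamide
Conditions: 4-methoxybenzyl alcohol, NaH, THF, 0 °C → rt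
Reagents that add atoms: 4-methoxybenzyl alcohol COc1ccc(CO)cc1
Why: Williamson ether synthesis, the alkoxide displacing the activated α-chloride by SN2 while the Weinreb amide is inert to alkoxide.

Step 4
Reactants: 7 N-methoxy-2-[(4-methoxyphenyl)methoxy]-N-methylacetamide; 8 ethynylmagnesium bromide
Product: 9 1-[(4-methoxyphenyl)methoxy]but-3-yn-2-one
Conditions: THF, −78 → 0 °C; inverse quench into cold 1 M HCl
Reagents that add atoms: none
Why: Weinreb ketone synthesis, in which the chelated tetrahedral adduct prevents over-addition and the acidic inverse quench keeps the liberated amine from adding to the ynone.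

Step 5
Reactants: 5 2-[(4S)-2,2-dimethyl-1,3-dioxolan-4-yl]prop-2-enoic acid; 9 1-[(4-methoxyphenyl)methoxy]but-3-yn-2-one
Product: 10 (1E)-4-[(4-methoxyphenyl)methoxy]-3-oxobut-1-en-1-yl 2-[(4S)-2,2-dimethyl-1,3-dioxolan-4-yl]prop-2-enoate
Conditions: N-methylmorpholine (10 mol %), CH2Cl2, 0 °C → rt
Reagents that add atoms: none
Why: Tertiary-amine-catalysed conjugate addition of a carboxylic acid to a terminal ynone (as known for propiolates) should give the thermodynamically preferred E enol ester, so that the future C8 oxygen arrives already acylated by the complete side chain; no stereocentre is formed.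

Step 6
Reactants: 11 acrolein; 12 1-(triphenyl-λ5-phosphanylidene)propan-2-one
Product: 13 (3E)-hexa-3,5-dien-2-one
Conditions: CH2Cl2, rt
Reagents that add atoms: none
Why: Wittig olefination with a stabilised ylide gives the E enone selectively.

Step 7
Reactants: 13 (3E)-hexa-3,5-dien-2-one
Product: 14 {[(3E)-hexa-1,3,5-trien-2-yl]oxy}tri(propan-2-yl)silane
Conditions: iPr3SiOTf, Et3N, CH2Cl2, 0 °C
Reagents that add atoms: triisopropylsilyl triflate CC(C)[Si](C(C)C)(C(C)C)OS(=O)(=O)C(F)(F)F
Why: Soft enolisation and O-silylation at the only enolisable position (the methyl group) gives the 2-silyloxy triene with the E geometry of the central alkene unchanged.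

Step 8
Reactants: 15 {[tert-butyl(dimethyl)silyl]oxy}acetaldehyde; 16 vinylmagnesium bromide
Product: 17 1-{[tert-butyl(dimethyl)silyl]oxy}but-3-en-2-ol (racemic)
Conditions: THF, −78 °C; cold 1 M HCl quench
Reagents that add atoms: none
Why: Grignard 1,2-addition to the aldehyde, the new carbinol centre being racemic and destroyed in the next step.

Step 9
Reactants: 17 1-{[tert-butyl(dimethyl)silyl]oxy}but-3-en-2-ol (racemic)
Product: 18 1-{[tert-butyl(dimethyl)silyl]oxy}but-3-en-2-one
Conditions: Dess–Martin periodinane, CH2Cl2, 0 °C → rt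
Reagents that add atoms: none
Why: Dess–Martin oxidation converts the allylic alcohol into the vinyl ketone under non-basic conditions that avoid Michael addition and polymerisation.

Step 10
Reactants: 10 (1E)-4-[(4-methoxyphenyl)methoxy]-3-oxobut-1-en-1-yl 2-[(4S)-2,2-dimethyl-1,3-dioxolan-4-yl]prop-2-enoate; 14 {[(3E)-hexa-1,3,5-trien-2-yl]oxy}tri(propan-2-yl)silane
Product: 19 (1S,5S,6S)-5-ethenyl-6-{[(4-methoxyphenyl)methoxy]acetyl}-3-{[tri(propan-2-yl)silyl]oxy}cyclohex-3-en-1-yl 2-[(4S)-2,2-dimethyl-1,3-dioxolan-4-yl]prop-2-enoate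
Conditions: (S)-o-tolyl-CBS oxazaborolidine·Tf2NH (20 mol %), CH2Cl2, −78 → −40 °C
Reagents that add atoms: none
Why: Lewis-acid-catalysed normal-demand [4+2] cycloaddition, concerted but asynchronous: the silyloxy-activated terminus C9 bonds first to the ketone-activated β-carbon C8, and formation of the C6–C7 bond closes ring B (six-membered carbocycle, intermolecular [4+2] mode, both components suprafacial). The closest known reaction types are the cationic-oxazaborolidine-catalysed enantioselective Diels–Alder reactions of 2-silyloxy dienes with acyclic (E)-β-substituted enones and the Diels–Alder reactions of (E)-β-acyloxy acryloyl dienophiles. C8 is fixed trans to C7 by the E geometry of the enol ester, and C6/C7 are fixed cis (vinyl and acyl on the same face) by the endo orientation of the catalyst-bound ketone together with the E geometry of the C1=C6 bond. The absolute configuration of the three centres comes from the catalyst, which blocks one face of the enone. The step needs regio-, peri- and chemoselectivity: the silyloxy group on C10 ("para") and the vinyl group on C6 ("ortho") both pair C9 with C8 and C6 with C7, the silyloxy-bearing diene is the only electron-rich 4π unit of the triene, and the ketone-conjugated alkene is far more electrophilic than the α-branched acrylate of the side chain.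

Step 11
Reactants: 19 (1S,5S,6S)-5-ethenyl-6-{[(4-methoxyphenyl)methoxy]acetyl}-3-{[tri(propan-2-yl)silyl]oxy}cyclohex-3-en-1-yl 2-[(4S)-2,2-dimethyl-1,3-dioxolan-4-yl]prop-2-enoate; 18 1-{[tert-butyl(dimethyl)silyl]oxy}but-3-en-2-one
Product: 20 (1S,2S,3S,4S)-4-(4-{[tert-butyl(dimethyl)silyl]oxy}-3-oxobutyl)-3-ethenyl-2-{[(4-methoxyphenyl)methoxy]acetyl}-5-oxocyclohexyl 2-[(4S)-2,2-dimethyl-1,3-dioxolan-4-yl]prop-2-enoate
Conditions: TiCl4, CH2Cl2, −78 °C; aq. work-up
Reagents that add atoms: none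
Why: Mukaiyama–Michael addition of the regiodefined silyl enol ether to the TiCl4-activated vinyl ketone forms C1–C2, and the new C1 centre is set because the upper face of the enol ether is shielded by the cis-disposed C6 vinyl and C7 acyl groups, so that C2 enters anti to both (the usual 2,3-trans alkylation of a 3-substituted cyclohexanone enolate), which fixes the trans relationship at the future ring fusion.

Step 12
Reactants: 20 (1S,2S,3S,4S)-4-(4-{[tert-butyl(dimethyl)silyl]oxy}-3-oxobutyl)-3-ethenyl-2-{[(4-methoxyphenyl)methoxy]acetyl}-5-oxocyclohexyl 2-[(4S)-2,2-dimethyl-1,3-dioxolan-4-yl]prop-2-enoate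
Product: 21 (1S,2R,3S,4S)-4-[3-({[tert-butyl(dimethyl)silyl]oxy}methyl)but-3-en-1-yl]-3-ethenyl-2-{3-[(4-methoxyphenyl)methoxy]prop-1-en-2-yl}-5-methylidenecyclohexyl 2-[(4S)-2,2-dimethyl-1,3-dioxolan-4-yl]prop-2-enoate
Conditions: Zn, CH2Br2, TiCl4 (pre-formed reagent, excess), THF/CH2Cl2, 0 °C → rt
Reagents that add atoms: dibromomethane BrCBr
Why: Takai–Lombardo methylenation should convert all three ketones (C4, C10, C11) into 1,1-disubstituted alkenes with a non-basic gem-dimetallic reagent that leaves the esters, the epimerisable C1 and C7 centres and the β-acyloxy ketone (no E1cB) untouched; no stereocentre is formed.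

Step 13
Reactants: 21 (1S,2R,3S,4S)-4-[3-({[tert-butyl(dimethyl)silyl]oxy}methyl)but-3-en-1-yl]-3-ethenyl-2-{3-[(4-methoxyphenyl)methoxy]prop-1-en-2-yl}-5-methylidenecyclohexyl 2-[(4S)-2,2-dimethyl-1,3-dioxolan-4-yl]prop-2-enoate
Product: 22 (1R,2S,4aS,8aS)-7-({[tert-butyl(dimethyl)silyl]oxy}methyl)-1-{3-[(4-methoxyphenyl)methoxy]prop-1-en-2-yl}-4-methylidene-1,2,3,4,4a,5,6,8a-octahydronaphthalen-2-yl 2-[(4S)-2,2-dimethyl-1,3-dioxolan-4-yl]prop-2-enoate
Conditions: second-generation Grubbs catalyst (5 mol %), CH2Cl2, 40 °C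
Reagents that add atoms: none
Why: Ring-closing metathesis between the only monosubstituted alkene (the C6 vinyl group) and the C4 methylidene should close ring A as the trisubstituted cyclohexene, since every other pairing would give a four-membered ring or a tetrasubstituted alkene; no stereocentre changes.

Step 14
Reactants: 22 (1R,2S,4aS,8aS)-7-({[tert-butyl(dimethyl)silyl]oxy}methyl)-1-{3-[(4-methoxyphenyl)methoxy]prop-1-en-2-yl}-4-methylidene-1,2,3,4,4a,5,6,8a-octahydronaphthalen-2-yl 2-[(4S)-2,2-dimethyl-1,3-dioxolan-4-yl]prop-2-enoate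
Product: 23 (1R,2S,4aS,8aS)-7-({[tert-butyl(dimethyl)silyl]oxy}methyl)-1-(3-hydroxyprop-1-en-2-yl)-4-methylidene-1,2,3,4,4a,5,6,8a-octahydronaphthalen-2-yl 2-[(4S)-2,2-dimethyl-1,3-dioxolan-4-yl]prop-2-enoate
Conditions: DDQ, CH2Cl2/pH 7 buffer, 0 °C
Reagents that add atoms: none
Why: Oxidative cleavage of the 4-methoxybenzyl ether by DDQ (benzylic hydride abstraction, then hydrolysis) frees the C12 allylic alcohol while the silyl ether, the acetonide and the isolated alkenes are inert.

Step 15
Reactants: 23 (1R,2S,4aS,8aS)-7-({[tert-butyl(dimethyl)silyl]oxy}methyl)-1-(3-hydroxyprop-1-en-2-yl)-4-methylidene-1,2,3,4,4a,5,6,8a-octahydronaphthalen-2-yl 2-[(4S)-2,2-dimethyl-1,3-dioxolan-4-yl]prop-2-enoate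
Product: 25 2-[(1R,2S,4aS,8aS)-7-({[tert-butyl(dimethyl)silyl]oxy}methyl)-2-({2-[(4S)-2,2-dimethyl-1,3-dioxolan-4-yl]prop-2-enoyl}oxy)-4-methylidene-1,2,3,4,4a,5,6,8a-octahydronaphthalen-1-yl]prop-2-enoic acid, via enal 24 (not isolated)
Conditions: Dess–Martin periodinane, CH2Cl2, 0 °C; then NaClO2, NaH2PO4, 2-methylbut-2-ene, tBuOH/H2O, 0 °C → rt
Reagents that add atoms: sodium chlorite [Na+].[O-]Cl=O
Why: Dess–Martin oxidation to the 2-substituted acrolein followed by Pinnick oxidation (chlorite with an alkene scavenger for HOCl) should give the acrylic acid under neutral to mildly acidic conditions that do not touch the stereocentres.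

Step 16
Reactants: 25 2-[(1R,2S,4aS,8aS)-7-({[tert-butyl(dimethyl)silyl]oxy}methyl)-2-({2-[(4S)-2,2-dimethyl-1,3-dioxolan-4-yl]prop-2-enoyl}oxy)-4-methylidene-1,2,3,4,4a,5,6,8a-octahydronaphthalen-1-yl]prop-2-enoic acid
Product: 26 2-[(1R,2S,4aS,8aS)-2-{[(3S)-3,4-dihydroxy-2-methylidenebutanoyl]oxy}-7-(hydroxymethyl)-4-methylidene-1,2,3,4,4a,5,6,8a-octahydronaphthalen-1-yl]prop-2-enoic acid
Conditions: AcOH/THF/H2O (3:1:1), 40 °C
Reagents that add atoms: none
Why: Acid-catalysed hydrolysis should remove the terminal acetonide and the primary allylic silyl ether in one operation under conditions too mild to isomerise the exocyclic alkenes or transesterify the C8 ester.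

**Compound list**

1 | methyl 2-[(4S)-2,2-dimethyl-1,3-dioxolan-4-yl]acetate | COC(=O)C[C@H]1COC(C)(C)O1 | starting material
2 | methyl 3-(dimethylamino)-2-[(4S)-2,2-dimethyl-1,3-dioxolan-4-yl]propanoate (Mannich base, C-2 epimers) | COC(=O)C(CN(C)C)[C@H]1COC(C)(C)O1 | intermediate
3 | {2-[(4S)-2,2-dimethyl-1,3-dioxolan-4-yl]-3-methoxy-3-oxopropyl}trimethylammonium iodide | COC(=O)C(C[N+](C)(C)C)[C@H]1COC(C)(C)O1.[I-] | intermediate
4 | methyl 2-[(4S)-2,2-dimethyl-1,3-dioxolan-4-yl]prop-2-enoate | COC(=O)C(=C)[C@H]1COC(C)(C)O1 | intermediate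
5 | 2-[(4S)-2,2-dimethyl-1,3-dioxolan-4-yl]prop-2-enoic acid | OC(=O)C(=C)[C@H]1COC(C)(C)O1 | intermediate
6 | 2-chloro-N-methoxy-N-methylacetamide | CON(C)C(=O)CCl | starting material
7 | N-methoxy-2-[(4-methoxyphenyl)methoxy]-N-methylacetamide | CON(C)C(=O)COCc1ccc(OC)cc1 | intermediate
8 | ethynylmagnesium bromide | C#C[Mg]Br | starting material
9 | 1-[(4-methoxyphenyl)methoxy]but-3-yn-2-one | C#CC(=O)COCc1ccc(OC)cc1 | intermediate
10 | (1E)-4-[(4-methoxyphenyl)methoxy]-3-oxobut-1-en-1-yl 2-[(4S)-2,2-dimethyl-1,3-dioxolan-4-yl]prop-2-enoate | COc1ccc(COCC(=O)/C=C/OC(=O)C(=C)[C@H]2COC(C)(C)O2)cc1 | intermediate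
11 | acrolein | C=CC=O | starting material
12 | 1-(triphenyl-λ5-phosphanylidene)propan-2-one | CC(=O)C=P(c1ccccc1)(c1ccccc1)c1ccccc1 | starting material
13 | (3E)-hexa-3,5-dien-2-one | CC(=O)/C=C/C=C | intermediate
14 | {[(3E)-hexa-1,3,5-trien-2-yl]oxy}tri(propan-2-yl)silane | C=C(O[Si](C(C)C)(C(C)C)C(C)C)/C=C/C=C | intermediate
15 | {[tert-butyl(dimethyl)silyl]oxy}acetaldehyde | CC(C)(C)[Si](C)(C)OCC=O | starting material
16 | vinylmagnesium bromide | C=C[Mg]Br | starting material
17 | 1-{[tert-butyl(dimethyl)silyl]oxy}but-3-en-2-ol (racemic) | CC(C)(C)[Si](C)(C)OCC(O)C=C | intermediate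
18 | 1-{[tert-butyl(dimethyl)silyl]oxy}but-3-en-2-one | CC(C)(C)[Si](C)(C)OCC(=O)C=C | intermediate
19 | (1S,5S,6S)-5-ethenyl-6-{[(4-methoxyphenyl)methoxy]acetyl}-3-{[tri(propan-2-yl)silyl]oxy}cyclohex-3-en-1-yl 2-[(4S)-2,2-dimethyl-1,3-dioxolan-4-yl]prop-2-enoate | O=C(COCc1ccc(OC)cc1)[C@H]1[C@@H](C=C)C=C(O[Si](C(C)C)(C(C)C)C(C)C)C[C@@H]1OC(=O)C(=C)[C@H]1COC(C)(C)O1 | intermediate
20 | (1S,2S,3S,4S)-4-(4-{[tert-butyl(dimethyl)silyl]oxy}-3-oxobutyl)-3-ethenyl-2-{[(4-methoxyphenyl)methoxy]acetyl}-5-oxocyclohexyl 2-[(4S)-2,2-dimethyl-1,3-dioxolan-4-yl]prop-2-enoate | O=C(COCc1ccc(OC)cc1)[C@H]1[C@@H](C=C)[C@H](CCC(=O)CO[Si](C)(C)C(C)(C)C)C(=O)C[C@@H]1OC(=O)C(=C)[C@H]1COC(C)(C)O1 | intermediate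
21 | (1S,2R,3S,4S)-4-[3-({[tert-butyl(dimethyl)silyl]oxy}methyl)but-3-en-1-yl]-3-ethenyl-2-{3-[(4-methoxyphenyl)methoxy]prop-1-en-2-yl}-5-methylidenecyclohexyl 2-[(4S)-2,2-dimethyl-1,3-dioxolan-4-yl]prop-2-enoate | C=C(COCc1ccc(OC)cc1)[C@H]1[C@@H](C=C)[C@H](CCC(=C)CO[Si](C)(C)C(C)(C)C)C(=C)C[C@@H]1OC(=O)C(=C)[C@H]1COC(C)(C)O1 | intermediate
22 | (1R,2S,4aS,8aS)-7-({[tert-butyl(dimethyl)silyl]oxy}methyl)-1-{3-[(4-methoxyphenyl)methoxy]prop-1-en-2-yl}-4-methylidene-1,2,3,4,4a,5,6,8a-octahydronaphthalen-2-yl 2-[(4S)-2,2-dimethyl-1,3-dioxolan-4-yl]prop-2-enoate | C=C(COCc1ccc(OC)cc1)[C@H]1[C@H]2C=C(CO[Si](C)(C)C(C)(C)C)CC[C@@H]2C(=C)C[C@@H]1OC(=O)C(=C)[C@H]1COC(C)(C)O1 | intermediate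
23 | (1R,2S,4aS,8aS)-7-({[tert-butyl(dimethyl)silyl]oxy}methyl)-1-(3-hydroxyprop-1-en-2-yl)-4-methylidene-1,2,3,4,4a,5,6,8a-octahydronaphthalen-2-yl 2-[(4S)-2,2-dimethyl-1,3-dioxolan-4-yl]prop-2-enoate | C=C(CO)[C@H]1[C@H]2C=C(CO[Si](C)(C)C(C)(C)C)CC[C@@H]2C(=C)C[C@@H]1OC(=O)C(=C)[C@H]1COC(C)(C)O1 | intermediate
24 | (1R,2S,4aS,8aS)-7-({[tert-butyl(dimethyl)silyl]oxy}methyl)-4-methylidene-1-(3-oxoprop-1-en-2-yl)-1,2,3,4,4a,5,6,8a-octahydronaphthalen-2-yl 2-[(4S)-2,2-dimethyl-1,3-dioxolan-4-yl]prop-2-enoate | C=C(C=O)[C@H]1[C@H]2C=C(CO[Si](C)(C)C(C)(C)C)CC[C@@H]2C(=C)C[C@@H]1OC(=O)C(=C)[C@H]1COC(C)(C)O1 | intermediate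
25 | 2-[(1R,2S,4aS,8aS)-7-({[tert-butyl(dimethyl)silyl]oxy}methyl)-2-({2-[(4S)-2,2-dimethyl-1,3-dioxolan-4-yl]prop-2-enoyl}oxy)-4-methylidene-1,2,3,4,4a,5,6,8a-octahydronaphthalen-1-yl]prop-2-enoic acid | C=C(C(=O)O)[C@H]1[C@H]2C=C(CO[Si](C)(C)C(C)(C)C)CC[C@@H]2C(=C)C[C@@H]1OC(=O)C(=C)[C@H]1COC(C)(C)O1 | intermediate
26 | 2-[(1R,2S,4aS,8aS)-2-{[(3S)-3,4-dihydroxy-2-methylidenebutanoyl]oxy}-7-(hydroxymethyl)-4-methylidene-1,2,3,4,4a,5,6,8a-octahydronaphthalen-1-yl]prop-2-enoic acid (CNP0460913.4) | C=C(C(=O)O)[C@H]1[C@H]2C=C(CO)CC[C@@H]2C(=C)C[C@@H]1OC(=O)C(=C)[C@H](O)CO | target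

**Step count and risks**

Total step count: 16. Longest linear sequence: 10 steps (steps 3, 4, 5, 10, 11, 12, 13, 14, 15, 16; equally 1, 2, 5, 10–16).

Most likely to fail, step 10: the strongly Lewis-acidic catalyst may be bound by the ester, acetal and ether oxygens of 10, with loss of enantiofacial control. The reaction may also stop at the open Mukaiyama–Michael stage, or the acid may shift the silyl enol ether double bond. Fallback: the cycloaddition is run from 10 and 14 without any Lewis acid (toluene, 90 °C, BHT). Because 10 already carries the (S)-dioxolane ester, the thermal endo reaction should give 19 together with its (1R,5R,6R) diastereomer F1 as diastereomers, not enantiomers. They are separated by chromatography and the route is rejoined at 19. Stereocontrol thus moves from the catalyst to a classical separation on the resident stereocentre, at the cost of half the material.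

Second, step 11: TiCl4 may cleave the 4-methoxybenzyl ether or the acetonide, the 1,5-diketone may close by a Robinson-type aldol reaction, or facial selectivity at C1 may erode in the open transition state. Fallback: from 19 and 18 the same C1–C2 bond is made by an inverse-electron-demand hetero-Diels–Alder reaction (Yb(fod)3 cat., CH2Cl2, rt, or neat at 60 °C). Here 18 acts as a 1-oxadiene across the C1=C10 enol ether bond from the open lower face and should give the cis-fused dihydropyran ketal F2. Mild hydrolysis of the mixed silyl ketal (PPTS, aqueous acetone) then opens it to triketone 20.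

Third, step 1: the ester enolate may expel the β-oxygen of the dioxolane (ring-opening β-elimination) before it is trapped. Fallback: the methylene group is introduced on (S)-3-hydroxy-γ-butyrolactone F3, whose dianion (2 equiv LiN(iPr)2, THF, −78 °C) carries the β-oxygen as an alkoxide that cannot leave. Reaction with Eschenmoser's salt should give Mannich lactone F4, and MeI followed by NaHCO3 gives (S)-β-hydroxy-α-methylene-γ-butyrolactone F5. Acid-catalysed methanolysis in the presence of 2,2-dimethoxypropane (MeOH, TsOH cat.) traps the open diol as its acetonide and returns to ester 4.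

Further compounds
F1 | step 10 | (1R,5R,6R)-5-ethenyl-6-{[(4-methoxyphenyl)methoxy]acetyl}-3-{[tri(propan-2-yl)silyl]oxy}cyclohex-3-en-1-yl 2-[(4S)-2,2-dimethyl-1,3-dioxolan-4-yl]prop-2-enoate | O=C(COCc1ccc(OC)cc1)[C@@H]1[C@H](C=C)C=C(O[Si](C(C)C)(C(C)C)C(C)C)C[C@H]1OC(=O)C(=C)[C@H]1COC(C)(C)O1
F2 | step 11 | cis-fused 2-({[tert-butyl(dimethyl)silyl]oxy}methyl)-5-ethenyl-6-{[(4-methoxyphenyl)methoxy]acetyl}-8a-{[tri(propan-2-yl)silyl]oxy}-4a,5,6,7,8,8a-hexahydro-4H-chromen-7-yl 2-[(4S)-2,2-dimethyl-1,3-dioxolan-4-yl]prop-2-enoate (C-5, C-6, C-7 as in 19) | O=C(COCc1ccc(OC)cc1)[C@H]1[C@@H](C=C)[C@@H]2CC=C(CO[Si](C)(C)C(C)(C)C)O[C@]2(O[Si](C(C)C)(C(C)C)C(C)C)C[C@@H]1OC(=O)C(=C)[C@H]1COC(C)(C)O1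
F3 | step 1 | (4S)-4-hydroxyoxolan-2-one ((S)-3-hydroxy-γ-butyrolactone) | O=C1C[C@H](O)CO1
F4 | step 1 | (4S)-3-[(dimethylamino)methyl]-4-hydroxyoxolan-2-one | O=C1C(CN(C)C)[C@H](O)CO1
F5 | step 1 | (4S)-4-hydroxy-3-methylideneoxolan-2-one | O=C1C(=C)[C@H](O)CO1
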